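Birch leaves 6 % of its starting material at 8.00 min, and that leftover, set against the 38 % at 3.00 min, gives a pseudo-first-order loss constant of 0.369 min⁻¹ at its loading.

common to all: starting material 0.10 M

| flask | coupling partner | free catalyst | remark | time |
|---|---|---|---|---|
| cedar | 5.6 equiv (fed, over 4.0 min) | 2 mol% | run made earlier |  |
| larch | 8.8 equiv (fed, over 4.0 min) | 2 mol% | run made earlier |  |
| birch | 4 equiv (fed, over 4.0 min) | 4 mol% | run made earlier |  |
| flask | 4.00 equiv (fed, over 4.0 min) | 2 mol% |  | 10 min |

| run | time / min | target / % | starting material / % |
|---|---|---|---|
| cedar | 1.00 | 16 | 88 |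
| cedar | 3.00 | 36 | 63 |
| cedar | 5.00 | 53 | 42 |
| cedar | 8.00 | 77 | 27 |
| larch | 1.00 | 12 | 85 |
| larch | 3.00 | 36 | 65 |
| larch | 5.00 | 56 | 42 |
| larch | 8.00 | 76 | 26 |
| birch | 0.667 | 16 | 85 |
| birch | 1.33 | 32 | 69 |
| birch | 3.00 | 62 | 38 |
| birch | 8.00 | 95 | 6 |

(readings scatter by 1.5 percentage points)

- the earlier runs were read with a standard deviation of 1.5 percentage points

1. amount of target in percent of the starting material charged, at 30 s, 2.5 min and 10 min

We carry one quantity: the loss constant of starting material divided by the catalyst loading as a fraction, 9.23 min⁻¹. Its rule, with starting material at 0.10 M and partner at 4.00 equiv or more, is that equal loading times time gives equal course, and for the flask it means 0.185 min⁻¹. Cedar and larch test the rule. Their mean loss constant from 5.00 min to 8.00 min is 0.154 min⁻¹, and it puts their starting material at 36.0 % at 6.00 min, where the rule asks for birch's 38 %. Their readings also barely notice 5.6 equiv against 8.8 equiv of partner.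

That gives two ways to the flask. The first keeps the flask's partner feed and stretches birch, whose catalyst is 2.00 times the flask's, along the time axis: the flask's 10 min is birch at 5.00 min. Birch's early readings rise in proportion to time, so this way gives 6.00 %, 30.1 % and 81.8 %. The second keeps the flask's loading and reads the mean of cedar and larch, giving 7.00 %, 30.5 % and 80.5 %.

They agree at 2.5 min and part at the end by 1.3 points, where birch's constant per flask loading runs faster than cedar's and larch's. Birch's constant leans on a reading of 6 % with a scatter of 1.5 points, but its 5.00 min lies inside its readings, while the second way runs past its last reading, with more partner than the flask has. We commit to the first way's numbers.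

The forecast gave 5 %, 30 % and 80 %, holding that “the reaction is first order in catalyst and first order in starting material”; our last figure stands a little above it.

The flask gives 5.96 %, 31.3 % and 82.4 %.

    catalyst intermediate D → free catalyst + target (k = 0.680 s⁻¹)
    catalyst intermediate B ⇌ by-product + catalyst intermediate C (K = 0.300 M, k = 0.830 s⁻¹)
    coupling partner + free catalyst → catalyst intermediate A (k = 210 M⁻¹ s⁻¹)
    starting material + catalyst intermediate C ⇌ catalyst intermediate D (K = 14.0 M⁻¹, k = 3.10 M⁻¹ s⁻¹)
    catalyst intermediate A → catalyst intermediate B (k = 0.940 s⁻¹)

The flask stands at 82.4 % at 10 min, still short of its end, because two things act together, the time given and the way back from catalyst intermediate D to starting material and catalyst intermediate C; the same run without that way back gives 88.9 %. Our 0.185 min⁻¹ takes the flask's 44.6 % of starting material at 5.00 min to 17.7 % at 10.0 min, and the flask holds 17.5 %. Carried on to 100 min, it gives >99.9 % target, and the flask run that long holds 100 %.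

The numbers in the tables are simulated for an exercise.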